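## Retrosynthetic overview
1. The C11' carbinol comes last. Double methyl addition to an L-malic acid dioxolanone reveals the 10',11'-diol, and C10' (S) is the malic acid carbon.
2. C5–C1' is made by nickel reductive coupling of 5-bromo-6-hydroxymellein with the allylic acetate end of the C1'–C10' chain.
3. C8'–C9' is the key bond. A visible-light Ni/photoredox decarboxylative allylation joins L-malic acid acetonide to the ene-chlorination product of geranyl acetate.
4. The δ-lactone is the only ring formed; the arene is bought. It is closed by Br/Li exchange, CO2 capture and lactonisation of a symmetric 2,6-dibromide, and C3 (R) comes from (R)-propylene oxide.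

Assumption: L-malic acid acetonide (9) is purchased. If preferred, it is one step from L-malic acid with 2,2-dimethoxypropane and catalytic TsOH.

## Route

**Step 1**
Reactants: 1 (1-bromo-3,5-dimethoxybenzene); 2 ((R)-propylene oxide)
Product: 3, (R)-1-(3,5-dimethoxyphenyl)propan-2-ol
Conditions: Mg, THF; then CuI (10 mol%), 2 (1.2 equiv), −30 → 0 °C
Reagents that add atoms: none (both partners are numbered reactants)
Why: Copper-catalysed Grignard opening of a terminal epoxide is an SN2 attack at the CH2 terminus, so the C–O bond at the stereocentre is untouched and the R configuration of 2 is carried over.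

**Step 2**
Reactants: 3
Product: 4, (R)-1-(2,6-dibromo-3,5-dimethoxyphenyl)propan-2-ol
Conditions: NBS (2.1 equiv), MeCN, 0 °C → rt
Reagents that add atoms: N-bromosuccinimide, O=C1CCC(=O)N1Br
Why: In this electrophilic aromatic bromination each Br enters para to one OMe and ortho to the other, while the site between the two OMe groups has no para activation and is more hindered, and the secondary alcohol is not oxidised on this time scale.

**Step 3**
Reactants: 4
Product: 5, (R)-5-bromo-6,8-dimethoxy-3-methylisochroman-1-one
Conditions: n-BuLi (2.2 equiv), THF, −78 °C; CO2 (g); then 2 M HCl, cat. TsOH, PhMe, 50 °C (telescoped)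
Reagents that add atoms: carbon dioxide, O=C=O
Why: After O-deprotonation, stoichiometry limits Br/Li exchange to one of two equivalent bromides, and carboxylation followed by acid-catalysed δ-lactonisation closes the ring, leaves the second Br at C5 and does not break the C3–O bond (R retained).

**Step 4**
Reactants: 5
Product: 6, (R)-5-bromo-6,8-dihydroxy-3-methylisochroman-1-one (5-bromo-6-hydroxymellein)
Conditions: BBr3 (5 equiv), CH2Cl2, −78 °C → rt
Reagents that add atoms: none
Why: BBr3 cleaves both aryl methyl ethers (the carbonyl-chelated 8-OMe first), while the non-benzylic secondary lactone C–O bond and the aryl bromide survive.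

**Step 5**
Reactants: 7 (geranyl acetate)
Product: 8, (2E)-6-chloro-3,7-dimethylocta-2,7-dien-1-yl acetate (racemic at C6; this centre is destroyed in Step 6)
Conditions: Ca(OCl)2, CO2 (dry ice), CH2Cl2/H2O, 0 °C
Reagents that add atoms: hypochlorous acid generated from Ca(OCl)2/CO2, OCl
Why: Ene-type allylic chlorination (chloronium formation, then proton loss from a methyl) occurs at the electron-rich 6,7-alkene because the 2,3-alkene is deactivated by the allylic acetoxy group.

**Step 6 (key step)**
Reactants: 8 (1.5 equiv); 9 ((S)-2-(2,2-dimethyl-5-oxo-1,3-dioxolan-4-yl)acetic acid, limiting)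
Product: 10, (2E,6E)-9-[(4S)-2,2-dimethyl-5-oxo-1,3-dioxolan-4-yl]-3,7-dimethylnona-2,6-dien-1-yl acetate
Conditions: 4CzIPN (3 mol%), NiCl2·glyme (10 mol%), dtbbpy (12 mol%), Cs2CO3 (1.0 equiv), degassed DMA, 450 nm LEDs, 25 °C
Reagents that add atoms: none (CO2 and chloride are lost)
Why: Proposed new method: a redox-neutral, regioconvergent decarboxylative alkyl–allyl coupling not yet shown for an unactivated primary β-oxygenated acid with a secondary 2-methylallyl chloride; Ni(0) ionises the chloride (much faster than the primary acetate) to a π-allyl Ni(II) that equilibrates to the syn isomer; the excited photocatalyst oxidises the carboxylate, and CO2 loss gives the primary C9' radical, which unlike a C9' organometallic cannot β-eliminate the C10' oxygen and lies one carbon from C10', so S is untouched; radical capture gives Ni(III) and reductive elimination at the unsubstituted C8' terminus sets the E-6',7' alkene; the reduced photocatalyst returns Ni(I) to Ni(0); any O-allyl ester from carboxylate alkylation re-enters through Ni(0) ionisation, and direct radical SH2' addition to 8 gives the same product; closest known reactions are metallaphotoredox decarboxylative C(sp3)–C(sp3) coupling of acids with alkyl halides, Pd/photoredox decarboxylative allylation and Ni/Zn reductive alkyl halide–allylic acetate coupling.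

**Step 7**
Reactants: 6 (1.0 equiv); 10 (1.3 equiv)
Product: 11, (3R)-5-{(2E,6E)-9-[(4S)-2,2-dimethyl-5-oxo-1,3-dioxolan-4-yl]-3,7-dimethylnona-2,6-dien-1-yl}-6,8-dihydroxy-3-methylisochroman-1-one
Conditions: NiCl2·glyme (10 mol%), dtbbpy (10 mol%), Zn dust (2.5 equiv), DMA, 40 °C
Reagents that add atoms: none (bromide and acetate are lost)
Why: In this Ni-catalysed reductive cross-electrophile coupling of an aryl bromide with an allylic acetate, aryl–allyl reductive elimination occurs at the CH2 terminus to give the linear product; the 2'E geometry holds because syn/anti exchange would need a tertiary σ-allyl nickel, and the neutral conditions spare the lactone, the dioxolanone and both stereocentres.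

**Step 8**
Reactants: 11
Product: 12, (10'S)-verruculide B
Conditions: MeMgBr (6.5 equiv), THF, −78 → −20 °C; sat. aq. NH4Cl
Reagents that add atoms: methylmagnesium bromide, C[Mg]Br
Why: Two equivalents of Grignard first form the bis-phenoxide, whose chelated, strongly donor-substituted lactone carbonyl is inert at −20 °C or below; the acylal-type dioxolanone then takes two methyl groups (Grignard double addition with loss of acetone) to give the C10' OH and the C11' tertiary carbinol without breaking the C10'–O bond (S retained).

## Compound list
| No. | Name | SMILES | Role |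
|---|---|---|---|
| 1 | 1-bromo-3,5-dimethoxybenzene | COc1cc(Br)cc(OC)c1 | starting material |
| 2 | (R)-propylene oxide | C[C@@H]1CO1 | starting material |
| 3 | (R)-1-(3,5-dimethoxyphenyl)propan-2-ol | C[C@@H](O)Cc1cc(OC)cc(OC)c1 | intermediate |
| 4 | (R)-1-(2,6-dibromo-3,5-dimethoxyphenyl)propan-2-ol | C[C@@H](O)Cc1c(Br)c(OC)cc(OC)c1Br | intermediate |
| 5 | (R)-5-bromo-6,8-dimethoxy-3-methylisochroman-1-one | C[C@@H]1Cc2c(Br)c(OC)cc(OC)c2C(=O)O1 | intermediate |
| 6 | (R)-5-bromo-6,8-dihydroxy-3-methylisochroman-1-one | C[C@@H]1Cc2c(Br)c(O)cc(O)c2C(=O)O1 | intermediate |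
| 7 | geranyl acetate | CC(C)=CCC/C(C)=C/COC(C)=O | starting material |
| 8 | (2E)-6-chloro-3,7-dimethylocta-2,7-dien-1-yl acetate (racemic at C6) | C=C(C)C(Cl)CC/C(C)=C/COC(C)=O | intermediate |
| 9 | (S)-2-(2,2-dimethyl-5-oxo-1,3-dioxolan-4-yl)acetic acid (L-malic acid acetonide) | CC1(C)O[C@@H](CC(=O)O)C(=O)O1 | starting material |
| 10 | (2E,6E)-9-[(4S)-2,2-dimethyl-5-oxo-1,3-dioxolan-4-yl]-3,7-dimethylnona-2,6-dien-1-yl acetate | CC(=O)OC/C=C(\C)CC/C=C(\C)CC[C@@H]1OC(C)(C)OC1=O | intermediate |
| 11 | (3R)-5-{(2E,6E)-9-[(4S)-2,2-dimethyl-5-oxo-1,3-dioxolan-4-yl]-3,7-dimethylnona-2,6-dien-1-yl}-6,8-dihydroxy-3-methylisochroman-1-one | C[C@@H]1Cc2c(C/C=C(\C)CC/C=C(\C)CC[C@@H]3OC(C)(C)OC3=O)c(O)cc(O)c2C(=O)O1 | intermediate |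
| 12 | (10'S)-verruculide B | C/C(=C\Cc1c(O)cc(O)c2c1C[C@@H](C)OC2=O)CC/C=C(\C)CC[C@H](O)C(C)(C)O | target |

## Summary
Total step count: 8
Longest linear sequence: 6 (Steps 1, 2, 3, 4, 7, 8). The chain branch is 4 steps (5, 6, 7, 8).

**Three steps most likely to fail**

1. **Step 6 (proposed new step).**
   - Risks: slow oxidation of the electron-poor primary carboxylate, allyl homodimerisation, competing ionisation of the C1' acetate, and incomplete E selectivity. I estimate about 8:1 E:Z, with AgNO3–silica separation if needed.
   - Fallback (known chemistry, reversed polarity):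
     - Make the C8' allylic sulfone from 7 by SeO2/t-BuOOH oxidation, bromination and PhSO2Na displacement, with the acetate exchanged for a silyl ether.
     - Lithiate the sulfone and open (S)-2-(oxiran-2-yl)propan-2-ol at its CH2 terminus.
     - That epoxide comes from commercial methyl (S)-2,2-dimethyl-1,3-dioxolane-4-carboxylate by MeMgBr addition, acid hydrolysis, primary tosylation and K2CO3 closure.
     - Remove the sulfone with Pd(0)/LiBHEt3.

2. **Step 7.**
   - Risks: the aryl bromide is di-ortho-substituted, electron-rich and carries an acidic phenol. Slow turnover, hydrodebromination or reversible O-allylation are possible.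
   - Fallback: make the chain the nucleophile. Convert the allylic acetate of 10 to the allyl tributylstannane (Pd(0), hexabutylditin). Then run a Stille coupling with 6 or its bis-silyl ether (Pd2(dba)3, AsPh3, LiCl, DMF, 80 °C). This is the established way to allylate hindered bromoresorcylates and adds one step.

3. **Step 8.**
   - Risks: methyl addition to the isochromanone lactone, or enolisation of the dioxolanone.
   - Fallback: reorder the endgame so the Grignard never meets the lactone. Treat 10 with MeMgBr to give (10S)-10,11-dihydroxyfarnesol and selectively acetylate the primary allylic alcohol. Then carry out the aryl–allyl coupling with 6 as the last step. This adds one step.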